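A direct plan would join dimethyl 2,2-diprenylmalonate A1 and the dianion of the prenylated diketone A2 by acylation and Dieckmann closure to the achiral trione colupulone A3, and would then hydroxylate the dienolate of A3 at C4 with a chiral N-sulfonyloxaziridine. Its weakest steps would be (a) the one-flask acylation and ring closure, which would lack close precedent and would compete with O-acylation and retro-Claisen cleavage; (b) the hydroxylation, in which the reagent alone would have to tell apart the faces of a dienolate whose C3 and C5 flanks differ only one atom further out; (c) the dianion γ-alkylation that would make A2, a cryogenic step that adds length without complexity.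

The plan disconnects the C4–CH2 bond of the C4 prenyl group by a [3,3] shift from O5. It exploits that C6 of the cyclohexane ring is quaternary: in a 5-O-allyl enol ether the double bond can only be C4=C5, so a Claisen rearrangement can only end at the oxygen-bearing C4. One operation forms this bond, reveals the C5 ketone and carries the configuration of (R)-but-3-en-2-ol to the quaternary carbinol carbon; metathesis then trims butenyl to prenyl. The ring and all four ring oxygens are bought as an arene, so neither a condensation ring assembly nor an enolate hydroxylation with reagent-controlled face selection has a counterpart.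

Key step: step 6

Assumption: 2,6-dimethoxybenzene-1,4-diol (1) is bought (otherwise Na2S2O4 reduction of the quinone in water gives it); ring positions C1 to C6 follow the target name, and enolised triones are drawn in the tautomer of the target.

Step 1
Reactants: 1 2,6-dimethoxybenzene-1,4-diol; 2 2-methylpropanoic acid (1.2 equiv)
Product: 3 1-(3,6-dihydroxy-2,4-dimethoxyphenyl)-2-methylpropan-1-one
Conditions: BF3·OEt2 (solvent), 70 °C, 3 h, argon; then aq. NaOAc, rt
Reagents that add atoms: none
Why: Friedel–Crafts acylation of a hydroquinone with a carboxylic acid in BF3·OEt2 (O-acylation and Fries shift), which should go to one of the two equivalent free ring positions ortho to the unhindered hydroxyl and stop there because the ketone is held as its BF2 chelate; no stereocentre is formed.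

Step 2
Reactants: 3 1-(3,6-dihydroxy-2,4-dimethoxyphenyl)-2-methylpropan-1-one
Product: 4 1-[6-hydroxy-2,4-dimethoxy-3-(methoxymethoxy)phenyl]-2-methylpropan-1-one
Conditions: MOMCl (1.2 equiv), iPr2NEt (1.5 equiv), CH2Cl2, 0 °C → rt
Reagents that add atoms: chloromethyl methyl ether, COCCl
Why: Williamson-type O-alkylation to the methoxymethyl acetal: only the hydroxyl between the two methoxy groups should react, because the other is locked in a hydrogen bond to the ketone, and this marks the future C4 oxygen as the one protected oxygen.

Step 3
Reactants: 4 1-[6-hydroxy-2,4-dimethoxy-3-(methoxymethoxy)phenyl]-2-methylpropan-1-one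
Product: 6 1-[2,4,6-trihydroxy-3-(methoxymethoxy)phenyl]-2-methylpropan-1-one, via mono-demethylated phenol 5 (not isolated)
Conditions: NaSEt (8 equiv), DMF, 130 °C, 16 h, argon; then cold 0.5 M HCl to pH 4
Reagents that add atoms: none
Why: Nucleophilic (SN2) O-demethylation of aryl methyl ethers by thiolate: the methoxy groups ortho and para to the ketone release carbonyl-conjugated phenoxides and should be cleaved, whereas the acetal carbon is no SN2 electrophile and the acetal is stable to base; no stereocentre is involved.

Step 4
Reactants: 6 1-[2,4,6-trihydroxy-3-(methoxymethoxy)phenyl]-2-methylpropan-1-one; 7 (2R)-but-3-en-2-ol (1.1 equiv)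
Product: 8 1-{4-[(2S)-but-3-en-2-yloxy]-2,6-dihydroxy-3-(methoxymethoxy)phenyl}-2-methylpropan-1-one
Conditions: PPh3 (1.2 equiv), DIAD (1.2 equiv), THF, 0 °C → rt
Reagents that add atoms: none
Why: Mitsunobu etherification: the 4-hydroxyl para to the ketone is the most acidic and the only one not engaged with the acyl group, so it should be alkylated selectively, and the SN2 displacement of the oxyphosphonium ion inverts (R)-7 to the (S)-configured ether, which is the stereochemical source of the route.

Step 5
Reactants: 8 1-{4-[(2S)-but-3-en-2-yloxy]-2,6-dihydroxy-3-(methoxymethoxy)phenyl}-2-methylpropan-1-one; 9 1-bromo-3-methylbut-2-ene (2.3 equiv)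
Product: 11 5-[(2S)-but-3-en-2-yloxy]-3-hydroxy-4-(methoxymethoxy)-6,6-bis(3-methylbut-2-en-1-yl)-2-(2-methylpropanoyl)cyclohexa-2,4-dien-1-one, via monoprenyl arene 10 (not isolated)
Conditions: NaOMe (3.2 equiv), MeOH, 0 °C → rt, argon; then aq. NaH2PO4
Reagents that add atoms: none
Why: Alkylative dearomatisation of an acylphloroglucinol monoether (C-alkylation of the phenoxide dianion): the first prenyl group should enter the only unsubstituted ring carbon, ortho and para to the two phenoxides, and the second should enter the same carbon because this leads to the stabilised 2-acyl-1,3-dione enolate, while the protic medium disfavours O-alkylation and the product enolate is inert to methoxide; the ether stereocentre is not touched.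

Step 6
Reactants: 11 5-[(2S)-but-3-en-2-yloxy]-3-hydroxy-4-(methoxymethoxy)-6,6-bis(3-methylbut-2-en-1-yl)-2-(2-methylpropanoyl)cyclohexa-2,4-dien-1-one
Product: 12 (4S)-4-[(2E)-but-2-en-1-yl]-3-hydroxy-4-(methoxymethoxy)-6,6-bis(3-methylbut-2-en-1-yl)-2-(2-methylpropanoyl)cyclohex-2-ene-1,5-dione
Conditions: iPr2NEt (1.2 equiv), toluene (degassed), 105 °C, sealed tube, 12–24 h; then cold 5% citric acid
Reagents that add atoms: none
Why: Thermal Claisen rearrangement: O5, C5 and C4 of 11 are an allyl vinyl ether, and because C6 is quaternary the enol ether double bond can only be C4=C5, so the concerted suprafacial [3,3] shift through a six-membered transition state can only form the C4–CH2 bond, while C5 becomes the ketone and the 2-acyl enol stays as it is. The closest known reaction type is the O-to-C allyl shift of 3-allyloxy-enones (allyl enol ethers of cyclic 1,3-diones) to 2-allyl-1,3-diones, together with the 1,3-chirality transfer known for vinyl ethers of secondary allylic alcohols. No ring is closed. The new quaternary stereocentre C4 is controlled by the (S)-configured carbinol carbon of the ether: in the chair transition state its methyl group lies equatorial, since an axial methyl would meet the C6 substituent on C5, and this gives the (E)-alkene and delivers the chain to the face of C4 that corresponds to (4S). The step needs the concerted pathway to win over ionisation to a methylallyl cation and the chair to win over the boat; the amine keeps the acidic trione as its salt, which removes the acid that would catalyse ionisation and makes the enol ether more electron-rich, and the boat would push the allyl unit over the ring against a prenyl group on C6. The methoxymethyl group on O4 makes C4 non-enolisable once the bond is formed, so the configuration cannot be lost.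

Step 7
Reactants: 12 (4S)-4-[(2E)-but-2-en-1-yl]-3-hydroxy-4-(methoxymethoxy)-6,6-bis(3-methylbut-2-en-1-yl)-2-(2-methylpropanoyl)cyclohex-2-ene-1,5-dione; 13 2-methylbut-2-ene (co-solvent, large excess)
Product: 14 (4S)-3-hydroxy-4-(methoxymethoxy)-4,6,6-tris(3-methylbut-2-en-1-yl)-2-(2-methylpropanoyl)cyclohex-2-ene-1,5-dione
Conditions: second-generation Hoveyda–Grubbs catalyst, (H2IMes)Cl2Ru=CH(C6H4-2-OiPr) (5 mol %), 2-methylbut-2-ene/CH2Cl2 1:1, 40 °C, sealed tube
Reagents that add atoms: none
Why: Olefin cross-metathesis with a large excess of a trisubstituted alkene: the ethylidene end of the 1,2-disubstituted butenyl group should be exchanged for an isopropylidene end, the prenyl alkenes can only undergo degenerate exchange, and dilution in the alkene partner should suppress ring closure between the side chains on C4 and C6; the C4 stereocentre is not involved.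

Step 8
Reactants: 14 (4S)-3-hydroxy-4-(methoxymethoxy)-4,6,6-tris(3-methylbut-2-en-1-yl)-2-(2-methylpropanoyl)cyclohex-2-ene-1,5-dione
Product: 15 (4S)-3,4-dihydroxy-4,6,6-tris(3-methylbut-2-en-1-yl)-2-(2-methylpropanoyl)cyclohex-2-ene-1,5-dione
Conditions: ZnBr2 (1.5 equiv), n-PrSH (3 equiv), CH2Cl2, 0 °C, 10–15 min; then pH 7 phosphate buffer
Reagents that add atoms: none
Why: Lewis-acid-assisted cleavage of a methoxymethyl ether with thiol capture of the oxocarbenium ion, which is fast also for tertiary ethers: only the O–CH2 bond is broken, so the C4–O bond and the (4S) configuration are retained, and the short, cold, nearly neutral treatment should spare the prenyl groups and avoid an acyloin shift of the α-hydroxy ketone.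

Compound list
1 | 2,6-dimethoxybenzene-1,4-diol | COc1cc(O)cc(OC)c1O | starting material
2 | 2-methylpropanoic acid (isobutyric acid) | CC(C)C(=O)O | starting material
3 | 1-(3,6-dihydroxy-2,4-dimethoxyphenyl)-2-methylpropan-1-one | CC(C)C(=O)c1c(O)cc(OC)c(O)c1OC | intermediate
4 | 1-[6-hydroxy-2,4-dimethoxy-3-(methoxymethoxy)phenyl]-2-methylpropan-1-one | CC(C)C(=O)c1c(O)cc(OC)c(OCOC)c1OC | intermediate
5 | 1-[2,6-dihydroxy-4-methoxy-3-(methoxymethoxy)phenyl]-2-methylpropan-1-one | CC(C)C(=O)c1c(O)cc(OC)c(OCOC)c1O | intermediate (not isolated)
6 | 1-[2,4,6-trihydroxy-3-(methoxymethoxy)phenyl]-2-methylpropan-1-one | CC(C)C(=O)c1c(O)cc(O)c(OCOC)c1O | intermediate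
7 | (2R)-but-3-en-2-ol | C[C@@H](O)C=C | starting material
8 | 1-{4-[(2S)-but-3-en-2-yloxy]-2,6-dihydroxy-3-(methoxymethoxy)phenyl}-2-methylpropan-1-one | CC(C)C(=O)c1c(O)cc(O[C@@H](C)C=C)c(OCOC)c1O | intermediate
9 | 1-bromo-3-methylbut-2-ene (prenyl bromide) | CC(C)=CCBr | starting material
10 | 1-{4-[(2S)-but-3-en-2-yloxy]-2,6-dihydroxy-3-(methoxymethoxy)-5-(3-methylbut-2-en-1-yl)phenyl}-2-methylpropan-1-one | CC(C)C(=O)c1c(O)c(CC=C(C)C)c(O[C@@H](C)C=C)c(OCOC)c1O | intermediate (not isolated)
11 | 5-[(2S)-but-3-en-2-yloxy]-3-hydroxy-4-(methoxymethoxy)-6,6-bis(3-methylbut-2-en-1-yl)-2-(2-methylpropanoyl)cyclohexa-2,4-dien-1-one | CC(C)C(=O)C1=C(O)C(OCOC)=C(O[C@@H](C)C=C)C(CC=C(C)C)(CC=C(C)C)C1=O | intermediate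
12 | (4S)-4-[(2E)-but-2-en-1-yl]-3-hydroxy-4-(methoxymethoxy)-6,6-bis(3-methylbut-2-en-1-yl)-2-(2-methylpropanoyl)cyclohex-2-ene-1,5-dione | CC(C)=CCC1(CC=C(C)C)C(=O)C(C(=O)C(C)C)=C(O)[C@@](OCOC)(C/C=C/C)C1=O | intermediate
13 | 2-methylbut-2-ene | CC=C(C)C | starting material
14 | (4S)-3-hydroxy-4-(methoxymethoxy)-4,6,6-tris(3-methylbut-2-en-1-yl)-2-(2-methylpropanoyl)cyclohex-2-ene-1,5-dione | CC(C)=CCC1(CC=C(C)C)C(=O)C(C(=O)C(C)C)=C(O)[C@@](OCOC)(CC=C(C)C)C1=O | intermediate
15 | (4S)-3,4-dihydroxy-4,6,6-tris(3-methylbut-2-en-1-yl)-2-(2-methylpropanoyl)cyclohex-2-ene-1,5-dione | CC(C)=CCC1(CC=C(C)C)C(=O)C(C(=O)C(C)C)=C(O)[C@@](O)(CC=C(C)C)C1=O | target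

Total step count: 8. Longest linear sequence: 8 steps (1 to 15).

Steps most likely to fail

The rearrangement of step 6 may lose its stereochemical fidelity if the allylic C–O bond ionises before the concerted shift, or if part of the material passes through the boat; it may also be too slow below the temperature at which the prenyl groups begin to react. The fallback would replace chirality transfer by catalyst control and would set out from 6. Geminal prenylation of 6 under the conditions of step 5 would give 3,5-dihydroxy-4-(methoxymethoxy)-6,6-bis(3-methylbut-2-en-1-yl)-2-(2-methylpropanoyl)cyclohexa-2,4-dien-1-one F1. Its C4 would then be prenylated in a Tsuji–Trost asymmetric allylic alkylation of a 2-substituted cyclic 1,3-dione, with tert-butyl 3-methylbut-2-en-1-yl carbonate, the zerovalent palladium source Pd2(dba)3 and one enantiomer of N,N′-(cyclohexane-1,2-diyl)bis[2-(diphenylphosphanyl)benzamide], the enantiomer to be chosen by experiment. This would come back to the route at 14 and make steps 4, 6 and 7 unnecessary, at the price of catalyst-dependent enantioselectivity.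

The demethylation of step 3 may stall after the first methyl group, because the second cleavage has to generate a trianion, and the temperature then needed may cost the acetal. The fallback would lower the charge and would set out from 3.
- Both hydroxyls would be protected (NaH, MOMCl, THF) to give 1-[2,4-dimethoxy-3,6-bis(methoxymethoxy)phenyl]-2-methylpropan-1-one F2.
- Thiolate demethylation of this neutral ketone has to form only a dianion and would give 1-[2,4-dihydroxy-3,6-bis(methoxymethoxy)phenyl]-2-methylpropan-1-one F3.
- Mitsunobu etherification with 7 at the only non-chelated hydroxyl would give 1-{4-[(2S)-but-3-en-2-yloxy]-2-hydroxy-3,6-bis(methoxymethoxy)phenyl}-2-methylpropan-1-one F4.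
- Mild methanolysis (dilute HCl in MeOH, 0 °C) of the acetal ortho to the ketone, the more labile of the two because its phenol is carbonyl-conjugated, would come back to the route at 8.

The dearomatising alkylation of step 5 may suffer from O-alkylation, from attack at the oxygen-bearing or the acyl-bearing ring carbon in the second alkylation, or from incomplete second alkylation. The fallback would introduce the two prenyl groups on different substrates and would set out from 6. C-Prenylation of the free trihydroxy ketone with one equivalent of 9 in aqueous KOH, the substrate and medium with the best C-selectivity, would give 1-[2,4,6-trihydroxy-3-(methoxymethoxy)-5-(3-methylbut-2-en-1-yl)phenyl]-2-methylpropan-1-one F5. Mitsunobu etherification with 7 at its 4-hydroxyl would come back to the route at 10, now isolated and purified, which then needs only the single dearomatising alkylation to 11.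

Further compounds
F1 | step 6 | 3,5-dihydroxy-4-(methoxymethoxy)-6,6-bis(3-methylbut-2-en-1-yl)-2-(2-methylpropanoyl)cyclohexa-2,4-dien-1-one | CC(C)C(=O)C1=C(O)C(OCOC)=C(O)C(CC=C(C)C)(CC=C(C)C)C1=O
F2 | step 3 | 1-[2,4-dimethoxy-3,6-bis(methoxymethoxy)phenyl]-2-methylpropan-1-one | CC(C)C(=O)c1c(OCOC)cc(OC)c(OCOC)c1OC
F3 | step 3 | 1-[2,4-dihydroxy-3,6-bis(methoxymethoxy)phenyl]-2-methylpropan-1-one | CC(C)C(=O)c1c(OCOC)cc(O)c(OCOC)c1O
F4 | step 3 | 1-{4-[(2S)-but-3-en-2-yloxy]-2-hydroxy-3,6-bis(methoxymethoxy)phenyl}-2-methylpropan-1-one | CC(C)C(=O)c1c(OCOC)cc(O[C@@H](C)C=C)c(OCOC)c1O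
F5 | step 5 | 1-[2,4,6-trihydroxy-3-(methoxymethoxy)-5-(3-methylbut-2-en-1-yl)phenyl]-2-methylpropan-1-one | CC(C)C(=O)c1c(O)c(CC=C(C)C)c(O)c(OCOC)c1O
A1 | direct plan | dimethyl 2,2-bis(3-methylbut-2-en-1-yl)propanedioate | COC(=O)C(CC=C(C)C)(CC=C(C)C)C(=O)OC
A2 | direct plan | 2,9-dimethyldec-8-ene-3,5-dione | CC(C)C(=O)CC(=O)CCC=C(C)C
A3 | direct plan | colupulone, 3,5-dihydroxy-2-(2-methylpropanoyl)-4,6,6-tris(3-methylbut-2-en-1-yl)cyclohexa-2,4-dien-1-one | CC(C)C(=O)C1=C(O)C(CC=C(C)C)=C(O)C(CC=C(C)C)(CC=C(C)C)C1=O
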